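The readings come from a simulation for substances that don't exist, and the scatter is random.

The constants of this flask were not given, so I read two rates from the dusk run and built from them the one number I would carry over.

the same everywhere: left-handed substrate 0.020 M; right-handed substrate 0.020 M
- dusk: coupling partner 0.050 M (fed, over 2.0 h); free catalyst 50 µM; run made earlier; the fed solution adds 1.0 times the starting volume
- flask: coupling partner 0.0500 M (fed, over 2.0 h); free catalyst 100 µM; the fed solution adds 1.0 times the starting volume; time 4.0 h

dusk run (percent of the left-handed substrate and right-handed substrate together charged)

| time / min | left-handed substrate / % | right-handed substrate / % | left-handed product / % |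
|---|---|---|---|
| 4.00 | 50.1 | 51.3 | 0 |
| 12.0 | 48.2 | 50.3 | 2.6 |
| 20.0 | 46.7 | 49.5 | 2.8 |
| 30.0 | 43.6 | 48.5 | 5.8 |
| 40.0 | 41.9 | 49.4 | 10.2 |
| 60.0 | 35.9 | 46.4 | 16.1 |
| 80.0 | 32.9 | 42.1 | 22.0 |

(scatter of a reading: 1 percentage point)

- free catalyst is single-handed; left-handed substrate and right-handed substrate are mirror images of each other, charged as a racemate, each of them at the stated concentration
- amounts are per litre of the starting volume; all of the dose is in the solution fed
- steps under discussion: 2 free catalyst -> spent catalyst; coupling partner + free catalyst + left-handed substrate -> free catalyst + left-handed product; 2 free catalyst <-> resting dimer; coupling partner + free catalyst + right-handed substrate -> free catalyst + right-handed product; left-handed substrate <-> right-handed substrate; free catalyst <-> dormant form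
- an excess is the difference of the two amounts in percent of their sum
- an excess is below zero if the other one leads
- no earlier run changes the charge of free catalyst; that part of a forecast is a guess

- part of the left-handed substrate and right-handed substrate charged together that has reacted at 4.0 h
- excess of left-handed product over right-handed product in the product at 4.0 h
- excess of right-handed substrate over left-handed substrate among what is left of the two at 4.0 h

The first rate is the leak, the passing of right-handed substrate into its mirror image. At 80.0 min in the dusk run, left-handed substrate and left-handed product together stood 4.9 percentage points above that hand's share of the charge, a reading uncertain by about 1.4 points. The leak runs on the gap between the substrates, so I replaced the gap's curve by the mean of its 7 readings, 5.5 points, and the leak constant came out at 0.673 /h. Since each passage narrows the gap from both sides, the gap closes in a time of about 44.5 min.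

The second rate is the pull, the pseudo-first-order constant of coupling on left-handed substrate. Between 40.0 min and 80.0 min it read 0.473 /h.

Because the closing time is short against 4.0 h, I expected the gap to follow the late pull, so that the gap over the left-handed substrate equals the pull over twice the leak constant, the pull-to-leak ratio 0.351. Neglecting right-handed coupling, the excess of right-handed substrate is this ratio over two plus itself, 14.9%. No earlier run changes the catalyst charge, so using the dusk pull in this flask was my guess.

The forecast gave 70%, 76% and 23%, the last above mine, with the note “I assume racemisation is uncatalysed”. The flask gave 68.8%, 79.7% and 16.2%.

    2 free catalyst → spent catalyst (k = 3700 /M/h)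
    coupling partner + free catalyst + left-handed substrate → free catalyst + left-handed product (k = 2.30 × 10⁶ /M²/h)
    2 free catalyst ⇌ resting dimer, settled at all times (K = 3400 /M)
    coupling partner + free catalyst + right-handed substrate → free catalyst + right-handed product (k = 1.90 × 10⁵ /M²/h)
    left-handed substrate ⇌ right-handed substrate (k = 0.730 /h)
    free catalyst ⇌ dormant form (K = 0.530, k = 0.630 /h)

In this flask, coupling gave left-handed substrate a half-life of 0.91 h at 1.36 h, short against 4.0 h, while right-handed substrate had 18 h at 4.00 h, long against it. The pull of this flask's last 2.00 h gives a ratio of 0.423, hence an excess of 17.5% against 16.2%.

In the neighbour charged with 0.013 M of coupling partner, the mean pull over 4.0 h gives a ratio of 0.0956, hence an excess of 4.56%. That flask gave 2.87%.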